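(All runs come from a simulation for an exercise.)

A flask cannot stop for want of reagent while reagent is still in it, yet one of these runs seems to.

| setting | south-east | north | east | blue | grey |
|---|---|---|---|---|---|
| starting material | 0.38 M | 0.38 M | 0.19 M | 0.38 M | 0.38 M |
| reagent | 1.4 equiv | 2.2 equiv | 1 equiv | 1.00 equiv | 1.00 equiv |
| temperature | 105 °C | 116 °C | 105 °C | 100 °C | 120 °C |
| remark | run made earlier | run made earlier | run made earlier |  |  |
| time |  |  |  | 20 h | 20 h |

- south-east (time / h: double product / %, side product / %): 3.00: 16, 0; 8.00: 23, 8; 15.0: 31, 11; 25.0: 33, 19
- north (time / h: double product / %, side product / %): 1.33: 24, 5; 4.00: 45, 10; 6.00: 49, 14; 12.0: 52, 16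
- east (time / h: double product / %, side product / %): 3.00: 0, 0; 8.00: 11, 5; 15.0: 13, 11; 25.0: 18, 16

(scatter of a reading: 2 percentage points)



- the flask that comes out highest in share of double product in all that became double product or side product or isomer of the product, or "all alike" when all lie within 1.5 percentage points (blue / grey / all alike)
- share of double product in all that became double product or side product or isomer of the product, blue
- share of double product in all that became double product or side product or isomer of the product, grey

That run is north. If double product costs two of reagent and side product one, what north shows by 12.0 h has cost 1.20, of 2.2 equiv charged. Yet after 6.00 h double product moves from 49 % to 52 % and side product from 14 % to 16 %, about the scatter of 2 percentage points. And the two leave 32 points of the charge unseen.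

So I ask what the end state must be. I assume north's starting material is used up, and I read the gap as isomer of the product, which these runs do not report. At two of reagent per isomer, as for double product, the cost in north becomes 1.84, of 2.2 equiv charged. Double product and isomer would then sit at their equilibrium ratio for that temperature, under thermodynamic control. That is 0.615 of isomer per unit of double product; I call this reading, taken in north at 116 °C, the isomer tax.

The asked share, divided through by double product, is one over one plus the tax plus the side ratio. South-east at its last reading, at 105 °C and 1.4 equiv, gives a side ratio of 0.576. Carrying both readings over to blue unchanged, as an assumption, I reckon 45.6 % for blue.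

The forecast says blue, with 65 % (52 % to 77 %) for blue and 50 % (37 % to 63 %) for grey, on the ground that “cooler conditions favour double product”, and my figure for blue is lower.

The flask gives 46.5 % for blue and 37.3 % for grey, so blue comes out higher. In grey at 20.0 h, side product at 29.2 % stands above double product at 24.0 %. The isomer tax on those two amounts gives grey a share of 35.3 %.

    starting material + reagent → mono adduct + released group (k = 5.80 × 10⁻⁵ L mol⁻¹ s⁻¹, Ea = 108 kJ mol⁻¹)
    mono adduct → side product (k = 1.60 × 10⁻⁵ s⁻¹, Ea = 115 kJ mol⁻¹)
    reagent + mono adduct → double product + released group (k = 3.10 × 10⁻⁴ L mol⁻¹ s⁻¹, Ea = 88.0 kJ mol⁻¹)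
    double product ⇌ isomer of the product (K = 0.650, k = 1.80 × 10⁻⁴ s⁻¹, Ea = 103 kJ mol⁻¹, ΔH = −21.0 kJ mol⁻¹)
    (constants at 100 °C)

A neighbour of blue charged with 2.50 equiv of reagent holds 47.4 % double product and 7.16 % side product at 20.0 h. The isomer tax gives this neighbour a share of 56.6 %, and the computed share is 55.8 %.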